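Numbering: C1 = CO2H, C2 (=C2'H2), C3 = ring OCH, C4/C5 = ring CH2, C6 = ring CH, C6' = ring OCH2, C7/C8 = CH2, C9 = carbinol, C10 (=C10'H2), C11, C12, then the C13-C18 diene tail.
Enabling feature: in the tetrahydropyran (O, C3, C4, C5, C6, C6'), C6 holds two arms alike in constitution and in (R) configuration, C5-C4-C3(O)-C2(=CH2)-C1 and C7-C8-C9(O)-C10(=CH2)-C11. Only the O-C6' bond tells them apart and makes C6 a stereocentre.
Cuts, in retrosynthetic order: C1 acid to CH2OH; C11-C12 (allylic bromide + geranyl sulfone anion); ring O-C6' (secondary alkoxide + primary tosylate); C2-C3 and C9-C10 at once (alkenyllithium + bis-Weinreb amide); C6=C6' from the ketone of diethyl 4-oxopimelate.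
Forward: the C3-C9 core grows in both directions and the only ring closes in step 10. The arms are then told apart as 1,3-diol (chain arm) against lone primary alcohol (ring arm), the tail is joined at C11, and C1 is oxidised last.
Stereochemistry: C3 and C9 come from one double Corey-Bakshi-Shibata reduction (reagent control), C6 from the choice between two diastereotopic alkoxides in a chair transition state (substrate control), and the E-alkene from geranyl bromide.

Key step: step 10

Step 1
Reactants: 1 diethyl 4-oxoheptanedioate (diethyl 4-oxopimelate)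
Product: 2 diethyl 4-methylideneheptanedioate
Conditions: MePPh3Br, KOt-Bu, THF, 0 °C; then 1, 0 °C to rt
Reagents that add atoms: methyltriphenylphosphonium bromide, C[P+](c1ccccc1)(c1ccccc1)c1ccccc1.[Br-]
Why: Wittig methylenation, in which the non-stabilised ylide attacks the ketone far faster than the two esters and installs C6' as a methylene group on the future C6.

Step 2
Reactants: 2 diethyl 4-methylideneheptanedioate
Product: 3 N1,N7-dimethoxy-N1,N7-dimethyl-4-methylideneheptanediamide (bis-Weinreb amide)
Conditions: MeNH(OMe)·HCl, i-PrMgCl, THF, -20 to 0 °C; aq NH4Cl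
Reagents that add atoms: N,O-dimethylhydroxylamine hydrochloride, CNOC.Cl
Why: Ester aminolysis with the chloromagnesium amide of N,O-dimethylhydroxylamine is the standard entry to Weinreb amides and converts both identical termini (C3 and C9) in one operation.

Step 3
Reactants: 3 bis-Weinreb amide
Product: 5 4-(hydroxymethyl)-N1,N7-dimethoxy-N1,N7-dimethylheptanediamide, via B-alkyl-9-BBN adduct 4 (not isolated)
Conditions: 9-BBN (9-borabicyclo[3.3.1]nonane), THF, 0 °C to rt; then 30% H2O2, aq NaOAc, 0 °C to rt
Reagents that add atoms: 9-borabicyclo[3.3.1]nonane, [H]B1C2CCCC1CCC2 (its atoms stay only in 4); hydrogen peroxide, OO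
Why: Hydroboration-oxidation, in which 9-BBN places boron on the open terminus C6' of the 1,1-disubstituted alkene, leaves the amides alone at room temperature, and is followed by weakly basic peroxide to avoid hydroxyl-assisted loss of an amide.

Step 4
Reactants: 5 hydroxy bis-Weinreb amide
Product: 6 4-[(triethylsilyloxy)methyl]-N1,N7-dimethoxy-N1,N7-dimethylheptanediamide
Conditions: Et3SiCl, imidazole, CH2Cl2, 0 °C
Reagents that add atoms: chlorotriethylsilane, CC[Si](Cl)(CC)CC
Why: Standard silylation of a primary alcohol, giving a triethylsilyl ether that tolerates organolithium and borane reagents yet can later be removed by mild acid beside triisopropylsilyl ethers.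

Step 5
Reactants: 7 2-bromoprop-2-en-1-ol
Product: 8 (2-bromoprop-2-enyloxy)triisopropylsilane
Conditions: i-Pr3SiCl, imidazole, DMF, rt
Reagents that add atoms: chlorotriisopropylsilane, CC(C)[Si](Cl)(C(C)C)C(C)C
Why: Standard silylation, with the bulky triisopropylsilyl group chosen because it resists migration to a neighbouring carbanion in step 6 and to a neighbouring alkoxide in step 10.

Step 6
Reactants: 6 silylated bis-Weinreb amide; 8 (2-bromoprop-2-enyloxy)triisopropylsilane
Product: 10 6-[(triethylsilyloxy)methyl]-2,10-bis[(triisopropylsilyloxy)methyl]undeca-1,10-diene-3,9-dione (bis-enone), via 2-lithioallyl silyl ether 9 (not isolated)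
Conditions: 8 (2.6 equiv), t-BuLi (5.2 equiv), Et2O, -78 °C; then 6, -78 to -20 °C; aq NH4Cl
Reagents that add atoms: tert-butyllithium, [Li]C(C)(C)C (its lithium stays only in 9)
Why: Bromine-lithium exchange followed by acylation of the alkenyllithium with a Weinreb amide, where the chelated tetrahedral adducts persist until the quench, so each arm stops at the ketone and the C2-C3 and C9-C10 bonds form together.

Step 7
Reactants: 10 bis-enone
Product: 11 (3R,9R)-6-[(triethylsilyloxy)methyl]-2,10-bis[(triisopropylsilyloxy)methyl]undeca-1,10-diene-3,9-diol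
Conditions: (S)-Me-CBS oxazaborolidine [(3aS)-1-methyl-3,3-diphenyltetrahydro-1H,3H-pyrrolo[1,2-c][1,3,2]oxazaborole, C18H20BNO] (0.4 equiv), catecholborane (4 equiv), toluene, -78 °C; MeOH, then aq NaHCO3
Reagents that add atoms: none
Why: Corey-Bakshi-Shibata reduction, in which the branched alkenyl group acts as the large and the methylene chain as the small ketone substituent, so the (S)-catalyst should give the (R)-carbinol at C3 and C9 alike, catecholborane at low temperature spares the alkenes, and the minor sense is diverted into (R,S) diastereomers to be removed by chromatography here or after ring closure.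

Step 8
Reactants: 11 (3R,9R)-diol triethylsilyl ether
Product: 12 (3R,9R)-6-(hydroxymethyl)-2,10-bis[(triisopropylsilyloxy)methyl]undeca-1,10-diene-3,9-diol
Conditions: pyridinium p-toluenesulfonate (0.1 equiv), MeOH/CH2Cl2, 0 °C
Reagents that add atoms: none
Why: Acid-catalysed methanolysis of a silyl ether, in which the triethylsilyl group is lost far faster than the triisopropylsilyl groups and the weak acid cannot ionise the allylic alcohols.

Step 9
Reactants: 12 (3R,9R)-triol
Product: 13 C6' 4-methylbenzenesulfonate of triol 12 [(3R,9R)-diol primary tosylate; C6 not stereogenic]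
Conditions: TsCl (1.1 equiv), pyridine, CH2Cl2, 0 °C
Reagents that add atoms: p-toluenesulfonyl chloride, Cc1ccc(cc1)S(=O)(=O)Cl
Why: Selective sulfonylation, in which the open primary hydroxyl on C6' reacts well ahead of two secondary allylic hydroxyls that sit next to a branched alkene, the usual basis for monotosylation of primary/secondary polyols.

Step 10
Reactants: 13 (3R,9R)-diol primary tosylate
Product: 14 trans-2,5-disubstituted tetrahydropyran (3R,6S,9R): (3R)-5-[(3S,6R)-6-{3-(triisopropylsilyloxy)prop-1-en-2-yl}oxan-3-yl]-2-[(triisopropylsilyloxy)methyl]pent-1-en-3-ol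
Conditions: NaH (1.2 equiv), THF (0.01 M), 0 °C to rt
Reagents that add atoms: none
Why: Intramolecular Williamson ether synthesis, in which NaH produces an alkoxide that fast proton transfer shares between O3 and O9, and either oxygen can displace the C6' tosylate by SN2. The closest known reaction type is the diastereotopic-group-selective cyclisation of pseudo-symmetric hydroxy sulfonates to cyclic ethers. The ring (O, C3, C4, C5, C6, C6') closes in the 6-exo-tet mode through a chair-like transition state with the leaving group outside the ring. With both carbinols (R), the chair that closes through one arm can seat the alkenyl group on C3 and the unused arm on C6 equatorially and ends in the trans (3R,6S) ring, while the chair through the other arm has to turn one of these groups axial and ends in the cis ring, so the configuration of C6 follows from which arm closes. The step therefore needs group selectivity, which rests on these two equatorial preferences and is supported by low temperature, by high dilution against intermolecular etherification, and by silyl groups that stay on O1 and O11 so that neither nucleophilic oxygen becomes blocked. A clear but imperfect preference is expected, so the cis isomer is to be removed by chromatography, and C3 and C9 are untouched because no bond to them breaks.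

Step 11
Reactants: 14 trans-tetrahydropyran bis(silyl ether)
Product: 15 (3R,6S,9R)-triol: (3R)-5-[(3S,6R)-6-(3-hydroxyprop-1-en-2-yl)oxan-3-yl]-2-methylidenepentane-1,3-diol
Conditions: Bu4NF (2.5 equiv), THF, rt
Reagents that add atoms: none
Why: Fluoride-induced desilylation removes both triisopropylsilyl groups and exposes the chemical difference between the arms, a 1,3-diol (O9/O11) on the chain arm against a lone primary alcohol (O1) on the ring arm.

Step 12
Reactants: 15 (3R,6S,9R)-triol
Product: 18 C1 tert-butyldimethylsilyl ether of triol 15 (O9 and O11 free; 3R,6S,9R), via cyclic phenylboronate 16 (not isolated), via silylated phenylboronate 17 (not isolated)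
Conditions: PhB(OH)2 (1.0 equiv), 4 Å molecular sieves, CH2Cl2, rt; t-BuMe2SiCl, imidazole, 0 °C to rt; then 30% H2O2, pH 7 buffer, THF, 0 °C
Reagents that add atoms: phenylboronic acid, OB(O)c1ccccc1 (its atoms stay only in 16 and 17); tert-butyldimethylsilyl chloride, CC(C)(C)[Si](C)(C)Cl
Why: Transient boronate protection, in which phenylboronic acid condenses only with the 1,3-diol to a six-membered dioxaborinane, the remaining C1 hydroxyl is silylated under standard conditions and oxidative work-up destroys the boronate, a sequence well known from site-selective functionalisation of sugars and polyols.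

Step 13
Reactants: 18 C1 silyl ether diol
Product: 19 C11 bromide: (3R)-2-(bromomethyl)-5-[(3S,6R)-6-{3-(tert-butyldimethylsilyloxy)prop-1-en-2-yl}oxan-3-yl]pent-1-en-3-ol
Conditions: CBr4 (1.05 equiv), PPh3 (1.1 equiv), CH2Cl2, -30 to 0 °C
Reagents that add atoms: carbon tetrabromide, BrC(Br)(Br)Br
Why: Appel reaction, in which one equivalent of reagent at low temperature activates the primary allylic hydroxyl on C11 ahead of the hindered secondary one, and direct or allylic displacement gives the same bromide because C11 and C10' are equivalent termini of one allyl unit.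

Step 14
Reactants: 20 geranyl bromide [(2E)-1-bromo-3,7-dimethylocta-2,6-diene]
Product: 21 geranyl phenyl sulfone [(2E)-3,7-dimethylocta-2,6-dienyl phenyl sulfone]
Conditions: PhSO2Na, DMF, rt
Reagents that add atoms: sodium benzenesulfinate, [Na+].[O-]S(=O)c1ccccc1
Why: SN2 S-alkylation of the sulfinate by a primary allylic bromide gives the sulfone with the E-alkene intact.

Step 15
Reactants: 19 C11 bromide; 21 geranyl phenyl sulfone
Product: 23 C12 phenyl sulfone of the full skeleton (3R,6S,9R,13E; both C12 epimers; C1 silyl ether), via lithiated geranyl sulfone 22 (not isolated)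
Conditions: 21 (2.3 equiv), n-BuLi (2.2 equiv), THF, -78 °C; then 19, -78 to -40 °C; aq NH4Cl
Reagents that add atoms: n-butyllithium, [Li]CCCC (its lithium stays only in 22)
Why: Alkylation of a sulfonyl-stabilised allyl carbanion (sulfone route to 1,5-dienes), in which the soft carbanion attacks the allylic bromide through its α-carbon to form C11-C12, the second equivalent takes up the hydroxyl proton, and four-membered ring closure by the alkoxide cannot compete at -78 °C.

Step 16
Reactants: 23 C12 phenyl sulfone
Product: 24 C1 tert-butyldimethylsilyl ether of the C1 alcohol with the complete chain (3R,6S,9R,13E)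
Conditions: PdCl2(dppp) [dppp = Ph2P(CH2)3PPh2] (0.1 equiv), LiBHEt3 (5 equiv), THF, 0 °C; aq NH4Cl
Reagents that add atoms: none
Why: Palladium-catalysed hydride desulfonylation of an allylic sulfone, in which zerovalent palladium formed in the flask ionises only the C12-S bond and hydride reaches the less substituted terminus C12 of the allyl complex, so the C13=C14 alkene should keep its place and E geometry while silyl ether, ring ether and alkoxide do not leave.

Step 17
Reactants: 24 C1 silyl ether
Product: 25 (3R,6S,9R,13E)-diol: (3R,7E)-1-[(3S,6R)-6-(3-hydroxyprop-1-en-2-yl)oxan-3-yl]-8,12-dimethyl-4-methylidenetrideca-7,11-dien-3-ol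
Conditions: Bu4NF, THF, 0 °C to rt
Reagents that add atoms: none
Why: Fluoride-induced desilylation frees the C1 alcohol without touching alkenes or stereocentres.

Step 18
Reactants: 25 (3R,6S,9R,13E)-diol
Product: 27 2-[(2R,5S)-5-[(3R,7E)-3-hydroxy-8,12-dimethyl-4-methylidenetrideca-7,11-dien-1-yl]oxan-2-yl]prop-2-enoic acid (target), via enal 26 (not isolated)
Conditions: 2,2,6,6-tetramethylpiperidin-1-oxyl (TEMPO, 0.1 equiv), PhI(OAc)2 (1.1 equiv), CH2Cl2, rt; then NaClO2, NaH2PO4, 2-methyl-2-butene, t-BuOH/H2O, 0 °C to rt
Reagents that add atoms: sodium chlorite, [Na+].[O-]Cl=O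
Why: Oxoammonium oxidation followed by Pinnick oxidation, in which the hindered oxidant takes the primary allylic alcohol well before the secondary C9 carbinol, and chlorite with excess 2-methyl-2-butene as hypochlorite trap turns the enal into the acrylic acid without attack on the trisubstituted alkenes.

Compound list
1 | diethyl 4-oxoheptanedioate | CCOC(=O)CCC(=O)CCC(=O)OCC | starting material
2 | diethyl 4-methylideneheptanedioate | C=C(CCC(=O)OCC)CCC(=O)OCC | intermediate
3 | N1,N7-dimethoxy-N1,N7-dimethyl-4-methylideneheptanediamide | C=C(CCC(=O)N(C)OC)CCC(=O)N(C)OC | intermediate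
4 | B-alkyl-9-BBN adduct of 3 (boron on C6') | CON(C)C(=O)CCC(CB1C2CCCC1CCC2)CCC(=O)N(C)OC | intermediate
5 | 4-(hydroxymethyl)-N1,N7-dimethoxy-N1,N7-dimethylheptanediamide | CON(C)C(=O)CCC(CO)CCC(=O)N(C)OC | intermediate
6 | 4-[(triethylsilyloxy)methyl]-N1,N7-dimethoxy-N1,N7-dimethylheptanediamide | CC[Si](CC)(CC)OCC(CCC(=O)N(C)OC)CCC(=O)N(C)OC | intermediate
7 | 2-bromoprop-2-en-1-ol | C=C(Br)CO | starting material
8 | (2-bromoprop-2-enyloxy)triisopropylsilane | C=C(Br)CO[Si](C(C)C)(C(C)C)C(C)C | intermediate
9 | [3-(triisopropylsilyloxy)prop-1-en-2-yl]lithium | [Li]C(=C)CO[Si](C(C)C)(C(C)C)C(C)C | intermediate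
10 | 6-[(triethylsilyloxy)methyl]-2,10-bis[(triisopropylsilyloxy)methyl]undeca-1,10-diene-3,9-dione | C=C(CO[Si](C(C)C)(C(C)C)C(C)C)C(=O)CCC(CO[Si](CC)(CC)CC)CCC(=O)C(=C)CO[Si](C(C)C)(C(C)C)C(C)C | intermediate
11 | (3R,9R)-6-[(triethylsilyloxy)methyl]-2,10-bis[(triisopropylsilyloxy)methyl]undeca-1,10-diene-3,9-diol | CC[Si](CC)(CC)OCC(CC[C@@H](O)C(=C)CO[Si](C(C)C)(C(C)C)C(C)C)CC[C@@H](O)C(=C)CO[Si](C(C)C)(C(C)C)C(C)C | intermediate
12 | (3R,9R)-6-(hydroxymethyl)-2,10-bis[(triisopropylsilyloxy)methyl]undeca-1,10-diene-3,9-diol | OCC(CC[C@@H](O)C(=C)CO[Si](C(C)C)(C(C)C)C(C)C)CC[C@@H](O)C(=C)CO[Si](C(C)C)(C(C)C)C(C)C | intermediate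
13 | C6' 4-methylbenzenesulfonate of 12, (3R,9R) | Cc1ccc(cc1)S(=O)(=O)OCC(CC[C@@H](O)C(=C)CO[Si](C(C)C)(C(C)C)C(C)C)CC[C@@H](O)C(=C)CO[Si](C(C)C)(C(C)C)C(C)C | intermediate
14 | (3R)-5-[(3S,6R)-6-{3-(triisopropylsilyloxy)prop-1-en-2-yl}oxan-3-yl]-2-[(triisopropylsilyloxy)methyl]pent-1-en-3-ol (trans ring) | C=C(CO[Si](C(C)C)(C(C)C)C(C)C)[C@H](O)CC[C@H]1CC[C@H](C(=C)CO[Si](C(C)C)(C(C)C)C(C)C)OC1 | intermediate
15 | (3R)-5-[(3S,6R)-6-(3-hydroxyprop-1-en-2-yl)oxan-3-yl]-2-methylidenepentane-1,3-diol | C=C(CO)[C@H](O)CC[C@H]1CC[C@H](C(=C)CO)OC1 | intermediate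
16 | O9,O11-phenylboronate (5-methylidene-2-phenyl-1,3,2-dioxaborinane) of 15, configuration as in 15 | C=C1COB(c2ccccc2)O[C@@H]1CC[C@H]3CC[C@H](C(=C)CO)OC3 | intermediate
17 | C1 tert-butyldimethylsilyl ether of 16 | C=C1COB(c2ccccc2)O[C@@H]1CC[C@H]3CC[C@H](C(=C)CO[Si](C)(C)C(C)(C)C)OC3 | intermediate
18 | C1 tert-butyldimethylsilyl ether of 15 (3R,6S,9R) | C=C(CO)[C@H](O)CC[C@H]1CC[C@H](C(=C)CO[Si](C)(C)C(C)(C)C)OC1 | intermediate
19 | (3R)-2-(bromomethyl)-5-[(3S,6R)-6-{3-(tert-butyldimethylsilyloxy)prop-1-en-2-yl}oxan-3-yl]pent-1-en-3-ol | C=C(CBr)[C@H](O)CC[C@H]1CC[C@H](C(=C)CO[Si](C)(C)C(C)(C)C)OC1 | intermediate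
20 | geranyl bromide | CC(C)=CCC/C(C)=C/CBr | starting material
21 | geranyl phenyl sulfone | CC(C)=CCC/C(C)=C/CS(=O)(=O)c1ccccc1 | intermediate
22 | α-lithiated geranyl phenyl sulfone | CC(C)=CCC/C(C)=C/C([Li])S(=O)(=O)c1ccccc1 | intermediate
23 | C12 phenyl sulfone (3R,6S,9R,13E; both C12 epimers), C1 silyl ether | C=C(CC(/C=C(\C)CCC=C(C)C)S(=O)(=O)c1ccccc1)[C@H](O)CC[C@H]1CC[C@H](C(=C)CO[Si](C)(C)C(C)(C)C)OC1 | intermediate
24 | C1 tert-butyldimethylsilyl ether of 25 (3R,6S,9R,13E) | C=C(CC/C=C(\C)CCC=C(C)C)[C@H](O)CC[C@H]1CC[C@H](C(=C)CO[Si](C)(C)C(C)(C)C)OC1 | intermediate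
25 | (3R,7E)-1-[(3S,6R)-6-(3-hydroxyprop-1-en-2-yl)oxan-3-yl]-8,12-dimethyl-4-methylidenetrideca-7,11-dien-3-ol | C=C(CC/C=C(\C)CCC=C(C)C)[C@H](O)CC[C@H]1CC[C@H](C(=C)CO)OC1 | intermediate
26 | C1 enal corresponding to 25 | C=C(CC/C=C(\C)CCC=C(C)C)[C@H](O)CC[C@H]1CC[C@H](C(=C)C=O)OC1 | intermediate
27 | 2-[(2R,5S)-5-[(3R,7E)-3-hydroxy-8,12-dimethyl-4-methylidenetrideca-7,11-dien-1-yl]oxan-2-yl]prop-2-enoic acid | C=C(CC/C=C(\C)CCC=C(C)C)[C@H](O)CC[C@H]1CC[C@H](C(=C)C(=O)O)OC1 | target

Total step count: 18
Longest linear sequence: 16 steps (1-4, 6-13, 15-18), from diethyl 4-oxoheptanedioate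

Steps most likely to fail

Step 10. The irreversible closure may discriminate too weakly between the two diastereotopic oxygens, because only two equatorial preferences separate the competing chairs. The fallback sets out from triol 12 and comes back to the route at 14. It raises C6' to the carbonyl level so that the choice of arm becomes reversible. Oxidative lactonisation of the 1,5-diol unit with 2,2,6,6-tetramethylpiperidin-1-oxyl and PhI(OAc)2 in CH2Cl2 should give the δ-lactone F1 through either arm. Reduction with i-Bu2AlH in toluene at -78 °C should then give the lactol F2. In the lactol the ring opens and recloses through the hydroxy aldehyde, in which C6 is again no stereocentre, so the arms can exchange and the diequatorial trans ring should accumulate. Ionic reduction with Et3SiH and BF3·OEt2 in CH2Cl2 at -78 °C then removes the anomeric hydroxyl through the cyclic oxocarbenium ion and leads to 14.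

Step 7. Facial discrimination between the branched alkenyl group and the methylene chain may be too weak, or conjugate reduction of the α-methylene ketones may compete. The fallback sets out from bis-amide 6 and comes back at 11, bypassing 10. It sets the carbinol centres while the C2-C3 and C9-C10 bonds are formed. Reduction with i-Bu2AlH in THF at -78 °C should convert both amides into the dialdehyde F3. A double asymmetric Nozaki-Hiyama-Kishi coupling with bromide 8 (CrCl2, catalytic NiCl2, a chiral oxazoline-sulfonamide ligand on chromium, Et3N, THF) should then add the alkenylchromium reagent to each aldehyde under ligand control. The ligand enantiomer is chosen to give the (R)-carbinols.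

Step 12. The boronate may be lost or may scramble while the silyl chloride is present, which would let silicon reach O9 or O11. The fallback sets out from triol 15 and comes back at 18. It replaces the transient mask by an isolated one. 2,2-Dimethoxypropane and catalytic pyridinium p-toluenesulfonate in CH2Cl2 should tie O9 and O11 into the acetonide alcohol F4. Treatment with t-BuMe2SiCl and imidazole should convert this into the acetonide silyl ether F5. Brief methanolysis with pyridinium p-toluenesulfonate in MeOH at rt should then release 18, since it cleaves the strained 1,3-dioxane ketal ahead of the primary silyl ether.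

Further compounds
F1 | step 10 | δ-lactone of 12 (C6' as ring carbonyl; 3R,9R; mixture at C6) | C=C(CO[Si](C(C)C)(C(C)C)C(C)C)[C@H](O)CCC1CC[C@H](C(=C)CO[Si](C(C)C)(C(C)C)C(C)C)OC1=O
F2 | step 10 | lactol from F1 (3R,9R; equilibrating at C6 and C6') | C=C(CO[Si](C(C)C)(C(C)C)C(C)C)[C@H](O)CCC1CC[C@H](C(=C)CO[Si](C(C)C)(C(C)C)C(C)C)OC1O
F3 | step 7 | 4-[(triethylsilyloxy)methyl]heptanedial | CC[Si](CC)(CC)OCC(CCC=O)CCC=O
F4 | step 12 | O9,O11-isopropylidene acetal of triol 15 (C1 hydroxyl free) | C=C1COC(C)(C)O[C@@H]1CC[C@H]2CC[C@H](C(=C)CO)OC2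
F5 | step 12 | C1 tert-butyldimethylsilyl ether of F4 | C=C1COC(C)(C)O[C@@H]1CC[C@H]2CC[C@H](C(=C)CO[Si](C)(C)C(C)(C)C)OC2
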